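**Retrosynthetic overview**

1. The target is a cyclobutane whose two adjacent quaternary carbons are each the spiro C5 (γ-carbon) of a 4-bromo-3-(1-acetoxybutyl)furan-2(5H)-one, with a trans CHBr–CHBr unit as the opposite edge. The strategy rests on this: the spiro–spiro bond joins two 2-oxyfuran γ-carbons, and the CHBr–CHBr edge is C2–C3 of L-tartaric acid with both C–O bonds exchanged for C–Br with inversion.
2. Endgame (24 ⇐ 22 ⇐ 19): C–Br from C–OTf by SN2 on the trans-cyclobutanediol; side-chain acetates from TES ethers.
3. Key disconnection (19 ⇐ 18): the C5–C5' bond, made by two-electron oxidation of a tartrate-tethered bis(2-silyloxyfuran); this closes the cyclobutane, the last ring formed.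
4. 18 ⇐ 17 ⇐ 16 ⇐ 15: the furans come from two 4-bromobutenolides (the first rings formed), made by bromolactonisation of a bis(allenic acid), itself from palladium-catalysed hydrocarboxylation of a bis(propargylic mesylate).
5. 15 ⇐ 10 + 6 + 5: the tartrate dialdehyde takes the (S)- and then the (R)-3-silyloxyhexyne; the lactol formed after the first addition keeps the two ends apart.

Key step: step 14

**Remarks on the chemistry (assumptions)**

- The two side-chain carbinol centres of the target have opposite configurations, one S and one R. The dispiro core is C2-symmetric, so it does not matter which end of the tartrate unit receives which alkyne.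
- Protecting groups are TBS on the tartrate oxygens and TES on the side chains. TBS resists 1,2-migration in steps 8–9 and its bulk favours the conformer with anti silyloxy groups and gauche furans. TES lets the acetates go in before the bromides.
- The lipase enantiopreference in steps 1–2 is the one predicted by the empirical size rule for secondary alcohols; the absolute configurations of 2 and 4 should be verified by Mosher ester analysis before the two series are carried forward.
- The carbinol centres made in steps 8 and 9, the allene axes of 16 and C5 of each ring in 17 are formed as mixtures. All are erased when 18 is formed.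

**Route**

Step 1
Reactants: 1 rac-hex-1-yn-3-ol
Product: 2 (R)-hex-1-yn-3-ol (recovered alcohol) and 3 (S)-hex-1-yn-3-yl acetate (both isolated)
Conditions: immobilised Candida antarctica lipase B, vinyl acetate, hexane, rt, run past half conversion
Reagents that add atoms: vinyl acetate CC(=O)OC=C
Why: Lipase-catalysed kinetic resolution by transesterification, in which ethynyl is the medium and propyl the large group so that the (S)-alcohol should be acylated and running past half conversion should leave 2 in high enantiomeric purity; no new stereocentre is made.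

Step 2
Reactants: 3 (S)-hex-1-yn-3-yl acetate
Product: 4 (S)-hex-1-yn-3-ol
Conditions: immobilised Candida antarctica lipase B, n-BuOH, t-BuOMe, rt, stopped before full conversion
Reagents that add atoms: none
Why: Lipase-catalysed alcoholysis has the same (S)-preference as step 1, so this second enantioselective pass should raise the purity of the (S)-series while freeing the alcohol under neutral conditions.

Step 3
Reactants: 2 (R)-hex-1-yn-3-ol
Product: 5 (R)-3-(triethylsilyloxy)hex-1-yne
Conditions: Et3SiCl, imidazole, CH2Cl2, 0 °C → rt
Reagents that add atoms: chlorotriethylsilane CC[Si](Cl)(CC)CC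
Why: Standard silylation of a secondary alcohol at oxygen, which leaves the stereocentre and the terminal alkyne untouched.

Step 4
Reactants: 4 (S)-hex-1-yn-3-ol
Product: 6 (S)-3-(triethylsilyloxy)hex-1-yne
Conditions: Et3SiCl, imidazole, CH2Cl2, 0 °C → rt
Reagents that add atoms: chlorotriethylsilane CC[Si](Cl)(CC)CC
Why: Standard silylation of a secondary alcohol at oxygen, which leaves the stereocentre and the terminal alkyne untouched.

Step 5
Reactants: 7 diethyl L-tartrate
Product: 8 diethyl (2R,3R)-2,3-bis(tert-butyldimethylsilyloxy)butanedioate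
Conditions: t-BuMe2SiOTf, 2,6-lutidine, CH2Cl2, 0 °C → rt
Reagents that add atoms: tert-butyldimethylsilyl triflate CC(C)(C)[Si](C)(C)OS(=O)(=O)C(F)(F)F
Why: The silyl triflate silylates both hindered α-hydroxy ester oxygens under non-epimerising conditions, so the two tartrate centres are carried over unchanged.

Step 6
Reactants: 8 diethyl (2R,3R)-2,3-bis(tert-butyldimethylsilyloxy)butanedioate
Product: 9 (2S,3S)-2,3-bis(tert-butyldimethylsilyloxy)butane-1,4-diol
Conditions: i-Bu2AlH, CH2Cl2, −78 → 0 °C; aq. KNaC4H4O6
Reagents that add atoms: none
Why: Hydride reduction of both esters to primary alcohols, with aluminium alkoxides at low temperature not expected to trigger 1,2-silyl migration (the descriptor changes only through the priority rules).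

Step 7
Reactants: 9 (2S,3S)-2,3-bis(tert-butyldimethylsilyloxy)butane-1,4-diol
Product: 10 (2R,3R)-2,3-bis(tert-butyldimethylsilyloxy)butanedial
Conditions: (COCl)2, DMSO, CH2Cl2, −78 °C; i-Pr2NEt, −78 → −40 °C; non-aqueous work-up, used at once
Reagents that add atoms: none
Why: Swern oxidation gives the dialdehyde without water (no hydrate) and, with a hindered amine at low temperature, without epimerising the α-silyloxy centres.

Step 8
Reactants: 10 (2R,3R)-2,3-bis(tert-butyldimethylsilyloxy)butanedial; 6 (S)-3-(triethylsilyloxy)hex-1-yne
Product: 12 (3R,4S)-3,4-bis(tert-butyldimethylsilyloxy)-5-[(3S)-3-(triethylsilyloxy)hex-1-yn-1-yl]oxolan-2-ol (mixture at C2 and C5), via lithium acetylide 11 (not isolated)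
Conditions: 6, n-BuLi, THF, −78 °C; added slowly to 10 (slight excess), THF, −78 °C; AcOH quench at −78 °C
Reagents that add atoms: none
Why: 1,2-Addition of a lithium acetylide to one aldehyde gives an alkoxide that closes at once onto the second aldehyde as a five-membered lactolate, which masks that carbon and so limits the reaction to one alkynylation; the new centres at C2 and C5 form as mixtures and are erased later.

Step 9
Reactants: 12 the lactol from step 8; 5 (R)-3-(triethylsilyloxy)hex-1-yne
Product: 14 (4S,13R)-8,9-bis(tert-butyldimethylsilyloxy)-4,13-bis(triethylsilyloxy)hexadeca-5,11-diyne-7,10-diol with C8 and C9 as in L-tartrate (mixture at C7 and C10), via alkynylmagnesium bromide 13 (not isolated)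
Conditions: 5 (2.5 equiv), EtMgBr, THF, 0 °C → rt; then 12, 0 °C → rt; aq. NH4Cl
Reagents that add atoms: none
Why: Alkynyl Grignard addition to a furanose-type lactol, in which the magnesium lactolate opens to the hydroxy aldehyde that a second equivalent of 13 traps, while magnesium alkoxides should not move the neighbouring TBS groups; the new carbinol centre forms as a mixture and is erased later.

Step 10
Reactants: 14 the bis(propargylic) diol
Product: 15 the 7,10-bis(methanesulfonate) of 14
Conditions: MsCl, Et3N, CH2Cl2, −40 → 0 °C; used crude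
Reagents that add atoms: methanesulfonyl chloride CS(=O)(=O)Cl
Why: Sulfonylation of both secondary propargylic alcohols under cold, mildly basic conditions that silyl ethers and alkynes tolerate.

Step 11
Reactants: 15 the bis(propargylic mesylate)
Product: 16 the bis(2,3-allenic acid): each CH(OMs)–C≡C unit has become CH=C=C(CO2H), the carboxyl sitting on the carbon that bears the 1-(triethylsilyloxy)butyl group (mixture of allene axis isomers)
Conditions: Pd(PPh3)4 (cat.), CO (1 atm), 2,6-lutidine, THF/H2O, rt
Reagents that add atoms: carbon monoxide [C-]#[O+]; water O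
Why: Hydrocarboxylation of propargylic mesylates, in which SN2' oxidative addition of zerovalent palladium gives an allenylpalladium that inserts CO and is hydrolysed to the allenic acid, the lutidine taking up the sulfonic acid so that the TES ethers survive.

Step 12
Reactants: 16 the bis(2,3-allenic acid)
Product: 17 the bis(4-bromobutenolide): 1,2-bis(tert-butyldimethylsilyloxy)ethane (both carbons as in L-tartrate) whose two carbons each carry C5 of a 4-bromofuran-2(5H)-one, one ring with a (1S)- and the other with a (1R)-1-(triethylsilyloxy)butyl group at C3 (mixture at C5 of both rings)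
Conditions: N-bromosuccinimide, K2CO3, MeCN, 0 °C, dark
Reagents that add atoms: N-bromosuccinimide O=C1CCC(=O)N1Br
Why: Bromolactonisation of 2,3-allenoic acids, in which bromine adds to the central allene carbon and the carboxylate closes on the γ-carbon to give the 4-bromobutenolide (both five-membered lactones form here); the C5 centres are mixtures that step 13 erases.

Step 13
Reactants: 17 the bis(4-bromobutenolide)
Product: 18 (1R,2R)-1,2-bis(tert-butyldimethylsilyloxy)-1-{3-bromo-5-(tert-butyldimethylsilyloxy)-4-[(1S)-1-(triethylsilyloxy)butyl]furan-2-yl}-2-{3-bromo-5-(tert-butyldimethylsilyloxy)-4-[(1R)-1-(triethylsilyloxy)butyl]furan-2-yl}ethane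
Conditions: t-BuMe2SiOTf, Et3N, CH2Cl2, 0 °C; rapid filtration through Et3N-deactivated silica
Reagents that add atoms: tert-butyldimethylsilyl triflate CC(C)(C)[Si](C)(C)OS(=O)(=O)C(F)(F)F
Why: Soft enolisation with O-silylation then γ-deprotonation aromatises each butenolide to a 2-silyloxyfuran, and because no free dienolate is formed the β-silyloxy group should not be eliminated.

Step 14
Reactants: 18 the tartrate-tethered bis(2-silyloxyfuran)
Product: 19 the dispiro bis(4-bromobutenolide) cyclobutane: the two spiro lactone oxygens trans to each other, each cis to the OTBS group on the neighbouring ring carbon, trans-bis(OTBS), with (1S)- and (1R)-1-(triethylsilyloxy)butyl side chains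
Conditions: (NH4)2Ce(NO3)6 (2.2 equiv, added slowly in MeCN), NaHCO3, MeCN/EtCN, −30 °C, high dilution
Reagents that add atoms: none
Why: One-electron oxidation of one silyloxyfuran by tetravalent cerium and loss of its silyl group should give a captodative 5-oxo-2,5-dihydrofuran-2-yl radical that attacks C5 of the second silyloxyfuran, and a second oxidation and desilylation then make the C5–C5' bond permanent and turn both furans into butenolides. The closest known reactions are the oxidative coupling of enol silanes with this oxidant, including C5–C5' dimerisation of 2-silyloxyfurans, and the oxidative cyclisation of 1,4-linked diester bis-enolates to cyclobutanes. The cyclobutane closes in the 4-exo-trig mode, the threo tether placing the two furans gauche when its bulky OTBS groups are anti. Each new spiro centre is set by the adjacent tartrate carbon: the C4–Br flank of each furan avoids the neighbouring OTBS group (allylic strain) and lies next to C–H, so each lactone oxygen ends cis to its neighbouring OTBS, and the C2-symmetric antiparallel stacking of the two rings puts the two lactone oxygens trans. The step needs γ,γ-coupling rather than bonding through C3, and ring closure rather than oligomerisation, tether cleavage or nitrate capture; C3 is blocked by the side chain (a C3 bond would also require a bridgehead alkene), and high dilution with slow addition of the oxidant serves the rest.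

Step 15
Reactants: 19 the dispiro bis(TBS) bis(TES) ether
Product: 20 the dispiro compound with free (1S)- and (1R)-1-hydroxybutyl side chains and both ring OTBS groups intact
Conditions: pyridinium p-toluenesulfonate (cat.), MeOH/CH2Cl2, 0 °C → rt
Reagents that add atoms: none
Why: Acid-catalysed methanolysis cleaves the secondary TES ethers far faster than the TBS ethers, which are flanked by quaternary spiro carbons (chemoselective silyl ether solvolysis), and touches no stereocentre.

Step 16
Reactants: 20 the side-chain diol
Product: 21 the side-chain diacetate with both ring OTBS groups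
Conditions: Ac2O, pyridine, 4-(dimethylamino)pyridine (cat.), CH2Cl2, 0 °C → rt
Reagents that add atoms: acetic anhydride CC(=O)OC(C)=O
Why: Nucleophile-catalysed O-acylation of the two secondary alcohols with retention, under conditions to which lactones, vinyl bromides and TBS ethers are inert.

Step 17
Reactants: 21 the diacetate bis(TBS) ether
Product: 22 the trans-cyclobutane-1,2-diol carrying both acetoxybutyl side chains
Conditions: HF (48 % aq.), MeCN, rt (→ 40 °C if slow), plastic vessel
Reagents that add atoms: none
Why: Acidic fluoride desilylation removes the two hindered TBS ethers while acetates, lactones and vinyl bromides are inert to HF; acid is chosen because an alkoxide on this cyclobutane could open the ring by a vinylogous retro-aldol reaction.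

Step 18
Reactants: 22 the trans-cyclobutane-1,2-diol
Product: 24 the target CNP0266230.1 (trans-dibromide with each bromine trans to the lactone oxygen on the neighbouring spiro carbon), via bis-triflate 23 (not isolated)
Conditions: Tf2O, 2,6-di-tert-butyl-4-methylpyridine, CH2Cl2, −40 → 0 °C; then Bu4NBr, 0 → 35 °C
Reagents that add atoms: tetrabutylammonium bromide CCCC[N+](CCCC)(CCCC)CCCC.[Br-]; triflic anhydride O=S(=O)(OS(=O)(=O)C(F)(F)F)C(F)(F)F (its atoms are carried only in 23)
Why: Sulfonylation then SN2 displacement, in which bromide replaces each cyclobutyl triflate with inversion and so sets both CHBr centres; the cis relationship of Br and OTf in the intermediate bromo triflate rules out bromonium participation, and bromide is a poor base for elimination to a cyclobutene.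

**Compound list**

1 | rac-hex-1-yn-3-ol | CCCC(O)C#C | starting material
2 | (R)-hex-1-yn-3-ol | CCC[C@@H](O)C#C | intermediate
3 | (S)-hex-1-yn-3-yl acetate | CCC[C@H](OC(C)=O)C#C | intermediate
4 | (S)-hex-1-yn-3-ol | CCC[C@H](O)C#C | intermediate
5 | (R)-3-(triethylsilyloxy)hex-1-yne | CCC[C@@H](O[Si](CC)(CC)CC)C#C | intermediate
6 | (S)-3-(triethylsilyloxy)hex-1-yne | CCC[C@H](O[Si](CC)(CC)CC)C#C | intermediate
7 | diethyl L-tartrate, (2R,3R) | CCOC(=O)[C@H](O)[C@@H](O)C(=O)OCC | starting material
8 | diethyl (2R,3R)-2,3-bis(tert-butyldimethylsilyloxy)butanedioate | CCOC(=O)[C@H](O[Si](C)(C)C(C)(C)C)[C@@H](O[Si](C)(C)C(C)(C)C)C(=O)OCC | intermediate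
9 | (2S,3S)-2,3-bis(tert-butyldimethylsilyloxy)butane-1,4-diol | OC[C@H](O[Si](C)(C)C(C)(C)C)[C@@H](O[Si](C)(C)C(C)(C)C)CO | intermediate
10 | (2R,3R)-2,3-bis(tert-butyldimethylsilyloxy)butanedial | O=C[C@H](O[Si](C)(C)C(C)(C)C)[C@@H](O[Si](C)(C)C(C)(C)C)C=O | intermediate
11 | lithium (3S)-3-(triethylsilyloxy)hex-1-yn-1-ide (from 6) | CCC[C@H](O[Si](CC)(CC)CC)C#C[Li] | intermediate
12 | (3R,4S)-3,4-bis(tert-butyldimethylsilyloxy)-5-[(3S)-3-(triethylsilyloxy)hex-1-yn-1-yl]oxolan-2-ol, mixture at C2 and C5 | CCC[C@H](O[Si](CC)(CC)CC)C#CC1[C@H](O[Si](C)(C)C(C)(C)C)[C@@H](O[Si](C)(C)C(C)(C)C)C(O)O1 | intermediate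
13 | [(3R)-3-(triethylsilyloxy)hex-1-yn-1-yl]magnesium bromide (from 5) | CCC[C@@H](O[Si](CC)(CC)CC)C#C[Mg]Br | intermediate
14 | (4S,13R)-8,9-bis(tert-butyldimethylsilyloxy)-4,13-bis(triethylsilyloxy)hexadeca-5,11-diyne-7,10-diol, C8/C9 as in L-tartrate, mixture at C7 and C10 | CCC[C@H](O[Si](CC)(CC)CC)C#CC(O)[C@H](O[Si](C)(C)C(C)(C)C)[C@@H](O[Si](C)(C)C(C)(C)C)C(O)C#C[C@@H](CCC)O[Si](CC)(CC)CC | intermediate
15 | 7,10-bis(methanesulfonate) of 14 | CCC[C@H](O[Si](CC)(CC)CC)C#CC(OS(C)(=O)=O)[C@H](O[Si](C)(C)C(C)(C)C)[C@@H](O[Si](C)(C)C(C)(C)C)C(OS(C)(=O)=O)C#C[C@@H](CCC)O[Si](CC)(CC)CC | intermediate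
16 | bis(2,3-allenic acid), tartrate carbons unchanged, side chains S and R, allene axes as mixtures | CCC[C@H](O[Si](CC)(CC)CC)C(C(=O)O)=C=C[C@H](O[Si](C)(C)C(C)(C)C)[C@@H](O[Si](C)(C)C(C)(C)C)C=C=C(C(=O)O)[C@@H](CCC)O[Si](CC)(CC)CC | intermediate
17 | tartrate-linked bis(4-bromobutenolide), tartrate carbons unchanged, side chains S and R, mixture at both ring C5 | CCC[C@H](O[Si](CC)(CC)CC)C1=C(Br)C(OC1=O)[C@H](O[Si](C)(C)C(C)(C)C)[C@@H](O[Si](C)(C)C(C)(C)C)C1OC(=O)C([C@@H](CCC)O[Si](CC)(CC)CC)=C1Br | intermediate
18 | (1R,2R)-1,2-bis(tert-butyldimethylsilyloxy)ethane bearing two 3-bromo-5-(tert-butyldimethylsilyloxy)-4-[1-(triethylsilyloxy)butyl]furan-2-yl groups, side chains (1S) and (1R) (key-step precursor) | CCC[C@H](O[Si](CC)(CC)CC)c1c(Br)c(oc1O[Si](C)(C)C(C)(C)C)[C@H](O[Si](C)(C)C(C)(C)C)[C@@H](O[Si](C)(C)C(C)(C)C)c1oc(O[Si](C)(C)C(C)(C)C)c([C@@H](CCC)O[Si](CC)(CC)CC)c1Br | intermediate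
19 | 4,10-dibromo-11,12-bis(tert-butyldimethylsilyloxy)-3,9-bis[1-(triethylsilyloxy)butyl]-1,7-dioxadispiro[4.0.4.2]dodeca-3,9-diene-2,8-dione, lactone oxygens trans, each cis to the adjacent OTBS (key-step product) | CCC[C@H](O[Si](CC)(CC)CC)C1=C(Br)[C@@]2(OC1=O)[C@H](O[Si](C)(C)C(C)(C)C)[C@@H](O[Si](C)(C)C(C)(C)C)[C@@]21OC(=O)C([C@@H](CCC)O[Si](CC)(CC)CC)=C1Br | intermediate
20 | side-chain diol of 19 (TES removed) | CCC[C@H](O)C1=C(Br)[C@@]2(OC1=O)[C@H](O[Si](C)(C)C(C)(C)C)[C@@H](O[Si](C)(C)C(C)(C)C)[C@@]21OC(=O)C([C@@H](CCC)O)=C1Br | intermediate
21 | side-chain diacetate, ring bis(TBS) ether | CCC[C@H](OC(C)=O)C1=C(Br)[C@@]2(OC1=O)[C@H](O[Si](C)(C)C(C)(C)C)[C@@H](O[Si](C)(C)C(C)(C)C)[C@@]21OC(=O)C([C@@H](CCC)OC(C)=O)=C1Br | intermediate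
22 | trans-cyclobutane-11,12-diol diacetate | CCC[C@H](OC(C)=O)C1=C(Br)[C@@]2(OC1=O)[C@H](O)[C@@H](O)[C@@]21OC(=O)C([C@@H](CCC)OC(C)=O)=C1Br | intermediate
23 | 11,12-bis(trifluoromethanesulfonate) of 22 | CCC[C@H](OC(C)=O)C1=C(Br)[C@@]2(OC1=O)[C@H](OS(=O)(=O)C(F)(F)F)[C@@H](OS(=O)(=O)C(F)(F)F)[C@@]21OC(=O)C([C@@H](CCC)OC(C)=O)=C1Br | intermediate
24 | CNP0266230.1: 3,9-bis(1-acetoxybutyl)-4,10,11,12-tetrabromo-1,7-dioxadispiro[4.0.4.2]dodeca-3,9-diene-2,8-dione | CCC[C@H](OC(C)=O)C1=C(Br)[C@@]2(OC1=O)[C@@H](Br)[C@H](Br)[C@@]21OC(=O)C([C@@H](CCC)OC(C)=O)=C1Br | target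

**Step count**

Total: 18 steps. Longest linear sequence: 14 steps (7 → 24 through steps 5–18; the same length from 1 through steps 1, 2, 4 and 8–18).

**Steps most likely to fail**

1. Step 14 (cyclobutane closure). The radical cation may fragment at the furfurylic C–C bond of the tether, or a doubly oxidised species may split into two 5-(silyloxymethylidene)butenolides. Nitrate capture at C5 or intermolecular coupling may also outrun the strained 4-exo closure between two fully substituted carbons. Fallback, polar instead of radical: starting from 18, one equivalent of N-bromosuccinimide in CH2Cl2 at −78 °C should brominate one furan at C5 (a known reaction of 2-silyloxyfurans) to give the mono(5-bromobutenolide) mono(silyloxyfuran) F1. Either ring may react, since both regioisomers lead to the same product. AgOCOCF3 then ionises the tertiary allylic C–Br bond, and the remaining silyloxyfuran alkylates through its γ-carbon (silver-promoted C5 alkylation of silyloxyfurans by halides). The conformational control is the same, and the sequence rejoins the route at 19.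

2. Step 18 (double displacement). Bromide must enter each ring carbon on the face that carries the C4–Br flank of the neighbouring butenolide. The slow backside attack may let triflate ionisation with ring contraction, or attack at sulfur, take over. Fallback, redox-condensation instead of sulfonate displacement: starting from 22, PPh3 and CBr4 in CH2Cl2 (Appel reaction) activate one hydroxyl at a time as an alkoxyphosphonium ion whose own bromide counter-ion displaces it with inversion. The reaction passes through the cis-bromohydrin F2 (drawn for the ring carbon next to the (S)-side-chain butenolide; its regioisomer behaves alike), and a second such exchange with the same reagents arrives at 24. No free bis-sulfonate is ever present.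

3. Step 8 (single alkynylation of the dialdehyde). A second acetylide addition may compete with lactolate closure, and hydration or α-epimerisation of the free dialdehyde may erode yield and stereochemical integrity. Fallback, desymmetrisation by oxidation state instead of by stoichiometry: starting from 9, oxidative lactonisation (TEMPO, PhI(OAc)2, CH2Cl2) gives (3R,4S)-3,4-bis(tert-butyldimethylsilyloxy)oxolan-2-one F3. Lithium acetylide 11 at −78 °C adds once, giving the hydroxy ynone F4 (in equilibrium with its cyclic hemiketal). NaBH4/CeCl3 in MeOH at −78 °C reduces the ketone to the primary/propargylic 1,4-diol F5. TEMPO with one equivalent of PhI(OAc)2 oxidises only the primary alcohol, and the resulting hydroxy aldehyde closes to lactol 12, where the route resumes.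

**Further compounds**

F1 | step 14 | mono(5-bromobutenolide) mono(2-silyloxyfuran) from 18 (bromide at C5 of the (S)-side-chain ring, mixture at that carbon) | CCC[C@H](O[Si](CC)(CC)CC)C1=C(Br)C(Br)(OC1=O)[C@H](O[Si](C)(C)C(C)(C)C)[C@@H](O[Si](C)(C)C(C)(C)C)c1oc(O[Si](C)(C)C(C)(C)C)c([C@@H](CCC)O[Si](CC)(CC)CC)c1Br
F2 | step 18 | cis-bromohydrin from 22 (one hydroxyl exchanged for bromine with inversion) | CCC[C@H](OC(C)=O)C1=C(Br)[C@@]2(OC1=O)[C@@H](Br)[C@@H](O)[C@@]21OC(=O)C([C@@H](CCC)OC(C)=O)=C1Br
F3 | step 8 | (3R,4S)-3,4-bis(tert-butyldimethylsilyloxy)oxolan-2-one | O=C1[C@H](O[Si](C)(C)C(C)(C)C)[C@@H](O[Si](C)(C)C(C)(C)C)CO1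
F4 | step 8 | hydroxy ynone: 1-hydroxy-2,3-bis(tert-butyldimethylsilyloxy)-7-(triethylsilyloxy)dec-5-yn-4-one, tartrate carbons unchanged, side chain S | CCC[C@H](O[Si](CC)(CC)CC)C#CC(=O)[C@H](O[Si](C)(C)C(C)(C)C)[C@@H](O[Si](C)(C)C(C)(C)C)CO
F5 | step 8 | 2,3-bis(tert-butyldimethylsilyloxy)-7-(triethylsilyloxy)dec-5-yne-1,4-diol, tartrate carbons unchanged, side chain S, mixture at C4 | CCC[C@H](O[Si](CC)(CC)CC)C#CC(O)[C@H](O[Si](C)(C)C(C)(C)C)[C@@H](O[Si](C)(C)C(C)(C)C)CO
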